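## Retrosynthetic overview

1. Target 13 ⇒ lactone 11 + geranyl bromide 12: O-alkylation of the only non-chelated phenol (6-OH) as the last step.
2. 11 ⇒ open-chain diketo-dioxinone 9: one flask closes first the benzene ring (aldol/dehydration, C8a–C4a bond), then the δ-lactone (C3–OH onto the masked C1 carboxyl), as in polyketide biosynthesis.
3. 9 ⇒ keto-dioxinone 4 (polyketide carbons C1–C6, carrying the future 5-OMe) + acid 6 (C4a carbonyl, C4–OAc, C3–O, 3-Me) by dianion C-acylation.
4. 4 ⇒ 2,2,6-trimethyl-4H-1,3-dioxin-4-one 1 + methoxyacetyl chloride 2; 6 ⇒ O-tert-butyl-L-threonine 5 (both stereocentres from the chiral pool, C–N exchanged for C–OAc with retention).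

Assumption: positions are given in isochromanone numbering; lithium species made as a separate stage before the next reagent is added are numbered, while fleeting mechanistic species (diazonium ion, aldol adducts, acyl ketene, phenoxide in equilibrium) are only described.

## Route

Step 1
Reactants: 1 2,2,6-trimethyl-4H-1,3-dioxin-4-one; 2 methoxyacetyl chloride
Product: 4 6-(3-methoxy-2-oxopropyl)-2,2-dimethyl-4H-1,3-dioxin-4-one, via lithium dienolate 3 (not isolated)
Conditions: 1 (2.0 equiv), LiN(SiMe3)2 (2.0 equiv), THF, −78 °C, 1 h; then 2 (1.0 equiv), −78 °C, 2 h; 1 M HCl quench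
Reagents that add atoms: none
Why: Vinylogous (γ-selective) Claisen C-acylation of lithium dienolate 3 by an acid chloride, a standard entry to 6-(2-oxoalkyl)dioxinones, in which the second equivalent of 3 deprotonates the more acidic product and so prevents double acylation; no stereocentre is formed.

Step 2
Reactants: 5 O-tert-butyl-L-threonine [(2S,3R)-2-amino-3-tert-butoxybutanoic acid]
Product: 6 (2S,3R)-2-acetoxy-3-tert-butoxybutanoic acid
Conditions: NaNO2 (3 equiv, in portions), AcOH, 15 °C → rt, 16 h
Reagents that add atoms: acetic acid, CC(=O)O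
Why: Nitrosative deamination (acetoxy-dediazoniation) in which the carboxylate displaces N2 and acetic acid opens the resulting α-lactone, so two inversions give net retention at C2 (the future C4; S here, R in the target only because the CIP priorities change), while C3 (future C3, R) and the tert-butyl ether are untouched.

Step 3
Reactants: 6 (2S,3R)-2-acetoxy-3-tert-butoxybutanoic acid; 4 6-(3-methoxy-2-oxopropyl)-2,2-dimethyl-4H-1,3-dioxin-4-one
Product: 9 (2R,3S)-2-tert-butoxy-7-(2,2-dimethyl-4-oxo-4H-1,3-dioxin-6-yl)-5-methoxy-4,6-dioxoheptan-3-yl acetate, via acyl imidazolide 7 (not isolated), via dilithium dianion 8 (not isolated)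
Conditions: 6, 1,1'-carbonyldiimidazole (1.05 equiv), THF, rt, 1 h, N2 purge; separately 4 (3 equiv), LiN(iPr)2 (6 equiv), THF, −78 → −40 °C, 1 h; solution of 7 added at −78 °C, 45 min; 1 M HCl quench at −78 °C
Reagents that add atoms: none
Why: Harris-type Claisen acylation of a 1,3-dicarbonyl dianion, in which the terminal methoxy-bearing carbanion of 8 is the most nucleophilic site, the N-acylimidazole is far more electrophilic than the acetate at −78 °C, and the product is held as its inert diketonate (which also shields the α-acetoxy stereocentre from enolisation) until the cold acidic quench; the excess of 8 absorbs the imidazole proton and deprotonates the product, and the only new sp3 centre (the methoxy carbon) later becomes aromatic.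

Step 4
Reactants: 9 (2R,3S)-2-tert-butoxy-7-(2,2-dimethyl-4-oxo-4H-1,3-dioxin-6-yl)-5-methoxy-4,6-dioxoheptan-3-yl acetate
Product: 11 (3R,4R)-6,8-dihydroxy-5-methoxy-3-methyl-1-oxo-3,4-dihydro-1H-2-benzopyran-4-yl acetate, via benzodioxinone 10 (not isolated)
Conditions: Et3N (2 equiv), CH2Cl2, rt, 16 h; then anisole (10 equiv), CF3CO2H (to 1:2 v/v with CH2Cl2), 0 °C → rt, 3 h
Reagents that add atoms: none
Why: Polyketide-type cyclisation cascade in which, under Et3N, the dioxinone α-carbon (future C8a) adds to the ketone next to the acetoxy carbon (future C4a) in a 6-enolexo aldol and dehydration/enolisation gives arene 10 with the carboxyl still masked as its acylal, after which CF3CO2H cleaves the tert-butyl ether (cation trapped by anisole) and the liberated C3 hydroxyl, the only free alcohol because the benzylic oxygen is already the acetate, lactonises by acid-catalysed intramolecular transacylation with loss of acetone to the six-membered lactone only; both stereocentres are carried unchanged from 6 and the benzylic one is no longer enolisable once the ring is aromatic.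

Step 5
Reactants: 11 (3R,4R)-6,8-dihydroxy-5-methoxy-3-methyl-1-oxo-3,4-dihydro-1H-2-benzopyran-4-yl acetate; 12 geranyl bromide [(2E)-1-bromo-3,7-dimethylocta-2,6-diene]
Product: 13 (3R,4R)-6-{[(2E)-3,7-dimethylocta-2,6-dien-1-yl]oxy}-8-hydroxy-5-methoxy-3-methyl-1-oxo-3,4-dihydro-1H-2-benzopyran-4-yl acetate (CNP0251645.2)
Conditions: 12 (1.05 equiv), K2CO3 (1.1 equiv), dry acetone, rt, 12 h
Reagents that add atoms: none
Why: Williamson ether synthesis that is regioselective because the 6-OH (para to the lactone carbonyl, not hydrogen-bonded) is far more acidic and nucleophilic than the 8-OH chelated to C1=O, so one equivalent of carbonate and the allylic bromide alkylate it alone with the E-olefin retained, while the secondary acetate and both stereocentres are inert to K2CO3 in dry acetone.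

## Compound list

1 | 2,2,6-trimethyl-4H-1,3-dioxin-4-one | CC1=CC(=O)OC(C)(C)O1 | starting material
2 | methoxyacetyl chloride | COCC(Cl)=O | starting material
3 | lithium 2,2-dimethyl-6-methylidene-6H-1,3-dioxin-4-olate (lithium dienolate of 1) | C=C1C=C(O[Li])OC(C)(C)O1 | intermediate
4 | 6-(3-methoxy-2-oxopropyl)-2,2-dimethyl-4H-1,3-dioxin-4-one | COCC(=O)CC1=CC(=O)OC(C)(C)O1 | intermediate
5 | O-tert-butyl-L-threonine, (2S,3R)-2-amino-3-tert-butoxybutanoic acid | OC(=O)[C@@H](N)[C@@H](C)OC(C)(C)C | starting material
6 | (2S,3R)-2-acetoxy-3-tert-butoxybutanoic acid | OC(=O)[C@@H](OC(C)=O)[C@@H](C)OC(C)(C)C | intermediate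
7 | (2S,3R)-3-tert-butoxy-1-(1H-imidazol-1-yl)-1-oxobutan-2-yl acetate (acyl imidazolide of 6) | O=C(n1ccnc1)[C@@H](OC(C)=O)[C@@H](C)OC(C)(C)C | intermediate
8 | dilithium dianion of 4, drawn as the bis-O-lithium enolate (ketone enolate towards the methoxy carbon, dioxinone as exocyclic dienolate) | COC=C(O[Li])C=C1C=C(O[Li])OC(C)(C)O1 | intermediate
9 | (2R,3S)-2-tert-butoxy-7-(2,2-dimethyl-4-oxo-4H-1,3-dioxin-6-yl)-5-methoxy-4,6-dioxoheptan-3-yl acetate (C5 epimers, partly enolised) | COC(C(=O)CC1=CC(=O)OC(C)(C)O1)C(=O)[C@@H](OC(C)=O)[C@@H](C)OC(C)(C)C | intermediate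
10 | (1R,2R)-2-tert-butoxy-1-(7-hydroxy-6-methoxy-2,2-dimethyl-4-oxo-4H-1,3-benzodioxin-5-yl)propyl acetate | COc1c(O)cc2OC(C)(C)OC(=O)c2c1[C@@H](OC(C)=O)[C@@H](C)OC(C)(C)C | intermediate
11 | (3R,4R)-6,8-dihydroxy-5-methoxy-3-methyl-1-oxo-3,4-dihydro-1H-2-benzopyran-4-yl acetate (cis) | COc1c(O)cc(O)c2c1[C@@H](OC(C)=O)[C@@H](C)OC2=O | intermediate
12 | geranyl bromide, (2E)-1-bromo-3,7-dimethylocta-2,6-diene | BrC/C=C(\C)CCC=C(C)C | starting material
13 | (3R,4R)-6-{[(2E)-3,7-dimethylocta-2,6-dien-1-yl]oxy}-8-hydroxy-5-methoxy-3-methyl-1-oxo-3,4-dihydro-1H-2-benzopyran-4-yl acetate (cis) | COc1c(OC/C=C(\C)CCC=C(C)C)cc(O)c2c1[C@@H](OC(C)=O)[C@@H](C)OC2=O | target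

## Step count and risks

Total steps: 5. Longest linear sequence: 4 steps (1 → 4 → 9 → 11 → 13, or 5 → 6 → 9 → 11 → 13).

Most likely to fail, first: step 3. The dianion may attack the acetate or remove the α-hydrogen of 7 (loss of the C4 configuration, β-elimination of tert-butoxide), or may acylate on oxygen. The fallback removes lithium enolates from the coupling. It sets out from 4: Me3SiCl/Et3N gives the mono(trimethylsilyl) enol ether F1, and LiN(iPr)2 followed by Me3SiCl turns this into the bis(trimethylsilyl) dienol ether F2, a Chan-type diene made before any acetate is present. Acid 6 is converted with 1-chloro-N,N,2-trimethylprop-1-en-1-amine (neutral, HCl-free, so the tert-butyl ether survives) into (2S,3R)-2-acetoxy-3-tert-butoxybutanoyl chloride F3. F2 and F3 are combined in CH2Cl2 at −78 → −20 °C (Mukaiyama-type Claisen acylation at the terminal methoxy-bearing carbon, no base present), and aqueous work-up brings the route back at 9.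

Second: step 4. The hindered, doubly α-oxygenated ketone may resist the aldol under Et3N, or the acylal may lactonise sluggishly in acid. The fallback unmasks the acyl ketene first. It sets out from 9: heating in toluene with methanol (110 °C) expels acetone, and methanol traps the acyl ketene to give the open-chain methyl triketo ester F4. NaOAc in MeOH then effects the aldol aromatisation through the free β-keto ester carbon (more nucleophilic than the dioxinone) to methyl resorcylate F5. CF3CO2H/anisole cleaves the tert-butyl ether and the hydroxy ester lactonises with loss of methanol, coming back to the route at 11.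

Third: step 2. The C4 configuration depends on clean retention, and the β-alkoxy group or incomplete acetate capture could erode yield or purity. The fallback separates the two events. It sets out from 5: NaNO2 in dilute aqueous H2SO4 (0 °C → rt) gives (2S,3R)-3-tert-butoxy-2-hydroxybutanoic acid F6 by hydroxy-dediazoniation with retention. Ac2O/pyridine with catalytic 4-(dimethylamino)pyridine then acetylates the hydroxyl (mixed anhydride hydrolysed on work-up), returning to the route at 6.

## Further compounds

F1 | step 3 | 6-[3-methoxy-2-(trimethylsilyloxy)prop-1-en-1-yl]-2,2-dimethyl-4H-1,3-dioxin-4-one | COCC(O[Si](C)(C)C)=CC1=CC(=O)OC(C)(C)O1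
F2 | step 3 | 6-[3-methoxy-2-(trimethylsilyloxy)prop-2-en-1-ylidene]-2,2-dimethyl-4-(trimethylsilyloxy)-6H-1,3-dioxine | COC=C(O[Si](C)(C)C)C=C1C=C(O[Si](C)(C)C)OC(C)(C)O1
F3 | step 3 | (2S,3R)-2-acetoxy-3-tert-butoxybutanoyl chloride | O=C(Cl)[C@@H](OC(C)=O)[C@@H](C)OC(C)(C)C
F4 | step 4 | methyl (8S,9R)-8-acetoxy-9-tert-butoxy-6-methoxy-3,5,7-trioxodecanoate (C6 epimers) | COC(=O)CC(=O)CC(=O)C(OC)C(=O)[C@@H](OC(C)=O)[C@@H](C)OC(C)(C)C
F5 | step 4 | methyl 2-[(1R,2R)-1-acetoxy-2-tert-butoxypropyl]-4,6-dihydroxy-3-methoxybenzoate | COC(=O)c1c(O)cc(O)c(OC)c1[C@@H](OC(C)=O)[C@@H](C)OC(C)(C)C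
F6 | step 2 | (2S,3R)-3-tert-butoxy-2-hydroxybutanoic acid | OC(=O)[C@@H](O)[C@@H](C)OC(C)(C)C
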